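The runs are simulated with made-up constants; the scatter is artificial.

The south-west flask cannot have stopped for want of G or Q on the overall equation. At 12 h its E equals 0.289 of the Q charged, which by that equation leaves 0.711 of the Q standing, yet between 9.0 h and 12 h E grows by 0.0260 of its final level. The number to carry is therefore Q's yield, the E gained by 12 h as a share of the Q charged. Its zero of scale is the overall equation, one E for each Q.

| flask | G | Q | E | time |
|---|---|---|---|---|
| south-west | 100 mM | 80.0 mM |  |  |
| north-west | 60.0 mM | 40.0 mM |  |  |
| west | 100 mM | 240 mM |  |  |
| east | 100 mM | 80.0 mM | 50.0 mM |  |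
| south | 50.0 mM | 26.0 mM |  | 12 h |

| south-west run: time / h | south-west run: [E] / mM | north-west run: time / h | north-west run: [E] / mM | west run: time / h | west run: [E] / mM | east run: time / h | east run: [E] / mM |
|---|---|---|---|---|---|---|---|
| 0.68 | 7.5 | 0.68 | 2.2 | 0.68 | 17.5 | 0.68 | 56.4 |
| 2.1 | 14.4 | 2.1 | 5.9 | 2.1 | 30.5 | 2.1 | 63.7 |
| 4.0 | 19.1 | 4.0 | 7.8 | 4.0 | 33.6 | 4.0 | 67.3 |
| 6.3 | 21.2 | 6.3 | 9.7 | 6.3 | 34.4 | 6.3 | 69.5 |
| 9.0 | 22.5 | 9.0 | 9.8 | 9.0 | 34.0 | 9.0 | 70.2 |
| 12 | 23.1 | 12 | 10.4 | 12 | 33.7 | 12 | 71.4 |

(standard deviation of a reading: 0.3 mM)

- Overall: G + Q -> E.
- Constant volume, constant temperature.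
- An order is taken over about fifteen percent of the charge, up and down.

1. the exponent of [G] in the starting rate at the charge of the south-west run (at the point where two percent of the G have become E) (one fixed amount of E, the same in the runs compared)
2. the exponent of [Q] in the starting rate at the charge of the south-west run (at the point where two percent of the G have become E)
3. E in the south run at 12 h, as a share of the G charged

My own ladder uses a filling time for each run: its E at 12 h divided by its mean rate up to the first reading. The west flask comes first at 1.31 h, the south-west flask next at 2.09 h, and the north-west flask after it at 3.21 h. Those mean rates stand at 3.41 between south-west and north-west, while the product of G and Q stands at 3.33, so I scale the rate by that product.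

The west flask holds more Q than G, and its yield is 0.140, so it is set aside. The south flask has Q as its limiting reagent, like the south-west and north-west flasks. Their yields, 0.289 at the larger G charge and 0.260 at the smaller, run on a straight line to 0.253 for the south flask, with a scatter of 0.00375 on the south-west yield and 0.00750 on the north-west yield. Its filling time comes to 3.75 h, and 12 h is 3.20 of those, so its reading at 12 h is a yield reading. I expect 13.1% of the G charged as E.

The forecast, holding that “the reaction stops because the active species dies, not because of reversal”, gives 13.6%, which is more than my figure, with range 11.8% to 15.8%. Its exponents are 0.93 for G and 0.97 for Q.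

The south flask gives 13.2%, and the exponents are 1.1 for G, above the forecast's, and 1.1 for Q. At the same amount of E made, the west rate is 3.2 times the south-west rate.

    G + Q → E (1.703 M⁻¹ h⁻¹)
    G + Q → X (2.610 M⁻¹ h⁻¹)
    Q → Ze (0.08172 h⁻¹)
    E + Q → X (0.1688 M⁻¹ h⁻¹)

The south flask's yield is 0.253, against the 0.253 reckoned. In the east flask, with the G and Q of the south-west flask, the yield is 0.268 against 0.289.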